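Ring B is cut at C7–C8 and C9–C10. Its tetrasubstituted C8=C9 alkene lies between the acyloxy-bearing C7 and the quaternary C10, which is the pattern an alkyne dienophile leaves behind. Ring A, with the C4 gem-dimethyl and the C10 methyl, is the ring alkene of β-cyclocitral. One enantioselective [4+2] cycloaddition of but-2-ynal to a (Z)-1-isovaleryloxy-2-silyloxy diene mounted on 2,6,6-trimethylcyclohexene should therefore close ring B and set C7 and C10. It leaves a C6 silyl enol ether (masked ketone, later the 6β-acetate) and a C9 formyl group for the side chain. The diene already carries the C7 isovalerate.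

Key step: step 6

Numbering: labdane numbering is used for all bicyclic compounds (ring A = C1–C5 and C10, ring B = C5–C10).
Assumption: the enantiomer of the oxazaborolidinium salt is taken to be the one exposing the face of bound 8 that leads to (7S,10S)-9.

Step 1
Reactants: 1 β-cyclocitral (2,6,6-trimethylcyclohex-1-ene-1-carbaldehyde)
Product: 2 2-chloro-1-(2,6,6-trimethylcyclohex-1-en-1-yl)ethan-1-ol (racemic)
Conditions: ICH2Cl, MeLi·LiBr, THF, −78 °C; AcOH, −78 °C
Reagents that add atoms: chloroiodomethane ClCI
Why: Chloromethyllithium, generated by iodine–lithium exchange in the presence of the non-enolisable aldehyde (halomethyllithium carbenoid addition under Barbier conditions), should add 1,2 to the formyl group, and the cold acidic quench keeps the alkoxide from closing to the epoxide; the carbinol centre is racemic and is removed in step 2.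

Step 2
Reactants: 2 2-chloro-1-(2,6,6-trimethylcyclohex-1-en-1-yl)ethan-1-ol
Product: 3 2-chloro-1-(2,6,6-trimethylcyclohex-1-en-1-yl)ethan-1-one
Conditions: Dess–Martin periodinane, CH2Cl2, 0 °C to rt
Reagents that add atoms: none
Why: Dess–Martin oxidation of the secondary allylic alcohol under neutral conditions should give the ketone without touching the primary chloride or the tetrasubstituted alkene.

Step 3
Reactants: 3 2-chloro-1-(2,6,6-trimethylcyclohex-1-en-1-yl)ethan-1-one; 4 3-methylbutanoic acid
Product: 5 2-oxo-2-(2,6,6-trimethylcyclohex-1-en-1-yl)ethyl 3-methylbutanoate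
Conditions: K2CO3, NaI (10 mol %), DMF, rt
Reagents that add atoms: none
Why: SN2 displacement of the carbonyl-activated primary chloride by the potassium carboxylate, with iodide (Finkelstein) catalysis, installs the future C7 ester, and the weakly basic carboxylate should not trigger Favorskii or elimination pathways.

Step 4
Reactants: 5 2-oxo-2-(2,6,6-trimethylcyclohex-1-en-1-yl)ethyl 3-methylbutanoate
Product: 6 (Z)-2-(tert-butyldimethylsilyloxy)-2-(2,6,6-trimethylcyclohex-1-en-1-yl)vinyl 3-methylbutanoate
Conditions: TBSOTf, Et3N, CH2Cl2, −78 to 0 °C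
Reagents that add atoms: tert-butyldimethylsilyl trifluoromethanesulfonate CC(C)(C)[Si](C)(C)OS(=O)(=O)C(F)(F)F
Why: Soft enolisation (silyl triflate and amine) at the only α-CH2 of the α-acyloxy ketone should give the silyl enol ether with the acyloxy group turned away from the bulky trimethylcyclohexenyl group and cis to the silyloxy group, which is the Z geometry.

Step 5
Reactants: 7 but-2-yn-1-ol
Product: 8 but-2-ynal
Conditions: activated MnO2, CH2Cl2, rt; filtered, dried over 4 Å sieves, used as solution
Reagents that add atoms: none
Why: MnO2 oxidation of the propargylic alcohol stops at the aldehyde, and the volatile ynal is kept in solution for direct use.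

Step 6
Reactants: 6 (Z)-2-(tert-butyldimethylsilyloxy)-2-(2,6,6-trimethylcyclohex-1-en-1-yl)vinyl 3-methylbutanoate; 8 but-2-ynal
Product: 9 (7S,10S)-6-(tert-butyldimethylsilyloxy)-7α-(3-methylbutanoyloxy)-12,13,14,15,16-pentanorlabda-5,8-dien-11-al
Conditions: 1-(2-methylphenyl)-3,3-diphenyltetrahydro-1H,3H-pyrrolo[1,2-c][1,3,2]oxazaborole (20 mol %, used as whichever enantiomer delivers the 7S,10S adduct), HN(SO2CF3)2 (17 mol %), CH2Cl2, −78 to −40 °C; Et3N quench
Reagents that add atoms: none
Why: Coordination of the formyl oxygen of 8 to the cationic boron lowers the alkyne LUMO, and the diene adds in one concerted but unsymmetrical [4+2] event in which the enol-ether carbon C7 engages the ynal β-carbon (C8) well before the crowded C9–C10 bond is complete. The closest known reactions are oxazaborolidinium-catalysed Diels–Alder additions of 2-silyloxy dienes, chiral boron Lewis acid catalysis of ynal cycloadditions, and thermal additions of 2,6,6-trimethylcyclohexenyl dienes to activated alkynes. Ring B is closed as a cyclohexa-1,4-diene by the intermolecular cycloaddition itself, both ring bonds being formed in that single step with no separate cyclisation. C7 and C10 are created together: both bonds form on one face of the diene, so the outward-pointing groups of the s-cis conformer (O7 and ring carbon C1) end up cis, which places the 7-ester trans to the C10 methyl (relative control by the Z geometry of 6), while the aryl groups of the catalyst cover one face of the bound ynal and fix the absolute sense. The step needs C7-to-C8 regiochemistry, secured by the C6 silyloxy group that makes C7 the nucleophilic terminus and by the tertiary C10 that carries the developing positive charge, and it needs cycloaddition to outrun Mukaiyama aldol addition at the formyl carbon, which the bulky tert-butyldimethylsilyl group, the low temperature and the slight deficit of acid over oxazaborolidine should ensure.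

Step 7
Reactants: 9 (7S,10S)-6-(tert-butyldimethylsilyloxy)-7α-(3-methylbutanoyloxy)-12,13,14,15,16-pentanorlabda-5,8-dien-11-al
Product: 10 6-(tert-butyldimethylsilyloxy)-7α-(3-methylbutanoyloxy)-13,14,15,16-tetranorlabda-5,8,11-triene
Conditions: Ph3PCH3Br, KN(SiMe3)2, THF, 0 °C; then 9, −78 to 0 °C
Reagents that add atoms: methyltriphenylphosphonium bromide C[P+](c1ccccc1)(c1ccccc1)c1ccccc1.[Br-]
Why: Wittig methylenation of the hindered, non-enolisable enal, whose formyl group sits in the same environment as that of β-cyclocitral, with pre-formed ylide (base in slight deficit) at low temperature should leave the ester, the silyl enol ether and the C7 centre untouched.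

Step 8
Reactants: 11 tert-butyl 3-oxobutanoate (tert-butyl acetoacetate)
Product: 12 tert-butyl (E)-3-(trifluoromethylsulfonyloxy)but-2-enoate
Conditions: Tf2O, aq. Me4NOH, hexanes, 5 °C
Reagents that add atoms: trifluoromethanesulfonic anhydride O=S(=O)(OS(=O)(=O)C(F)(F)F)C(F)(F)F
Why: Biphasic O-triflation of the non-chelated tetramethylammonium enolate of the β-keto ester should give the E enol triflate (triflate trans to the ester), the geometry needed at C13.

Step 9
Reactants: 10 6-(tert-butyldimethylsilyloxy)-7α-(3-methylbutanoyloxy)-13,14,15,16-tetranorlabda-5,8,11-triene; 13 9-borabicyclo[3.3.1]nonane (9-BBN); 12 tert-butyl (E)-3-(trifluoromethylsulfonyloxy)but-2-enoate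
Product: 15 tert-butyl (13E)-6-(tert-butyldimethylsilyloxy)-7α-(3-methylbutanoyloxy)labda-5,8,13-trien-15-oate, via B-alkyl-9-BBN adduct 14 (not isolated)
Conditions: 13, THF, rt to 40 °C; then 12, [1,1'-bis(diphenylphosphino)ferrocene]palladium dichloride PdCl2(dppf) (5 mol %), aq. K3PO4, DMF, rt
Reagents that add atoms: none
Why: Anti-Markovnikov hydroboration by 9-BBN should take only the monosubstituted C11=C12 alkene (both tetrasubstituted alkenes are inert to the bulky borane), and B-alkyl Suzuki–Miyaura coupling with the enol triflate proceeds with retention of its geometry to give the 13E enoate.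

Step 10
Reactants: 15 tert-butyl (13E)-6-(tert-butyldimethylsilyloxy)-7α-(3-methylbutanoyloxy)labda-5,8,13-trien-15-oate
Product: 16 tert-butyl (13E)-7α-(3-methylbutanoyloxy)-6-oxo-5α-labda-8,13-dien-15-oate
Conditions: Bu4NF, AcOH, THF, −20 to 0 °C
Reagents that add atoms: none
Why: Fluoride cleaves the silyl enol ether and acetic acid protonates the C6 enolate at C5 (kinetic enolate protonation) on the α face, the axial direction opposite to the two β-axial methyl groups on C4 and C10, which should give the trans ring fusion; in that product the C7–H lies close to the carbonyl plane, which together with the buffer should protect C7.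

Step 11
Reactants: 16 tert-butyl (13E)-7α-(3-methylbutanoyloxy)-6-oxo-5α-labda-8,13-dien-15-oate
Product: 17 tert-butyl (13E)-6β-hydroxy-7α-(3-methylbutanoyloxy)-5α-labda-8,13-dien-15-oate
Conditions: NaBH4, MeOH/THF, −20 to 0 °C
Reagents that add atoms: none
Why: In this NaBH4 ketone reduction hydride should attack C6 from the α face because the β face is covered by the syn-axial methyl groups on C4 and C10, giving the axial 6β alcohol; it is trans-diaxial to the 7α ester, so acyl migration is not possible, and the esters are not reduced.

Step 12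
Reactants: 17 tert-butyl (13E)-6β-hydroxy-7α-(3-methylbutanoyloxy)-5α-labda-8,13-dien-15-oate
Product: 18 tert-butyl (13E)-6β-acetoxy-7α-(3-methylbutanoyloxy)-5α-labda-8,13-dien-15-oate
Conditions: Ac2O, 4-(dimethylamino)pyridine (DMAP), pyridine, 40 °C
Reagents that add atoms: acetic anhydride CC(=O)OC(C)=O
Why: DMAP-catalysed acetylation (Steglich-type nucleophilic catalysis) of the only free hydroxyl should give the 6β-acetate, with gentle heating to overcome the axial, doubly flanked position.

Step 13
Reactants: 18 tert-butyl (13E)-6β-acetoxy-7α-(3-methylbutanoyloxy)-5α-labda-8,13-dien-15-oate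
Product: 19 (13E)-6β-acetoxy-7α-(3-methylbutanoyloxy)-5α-labda-8,13-dien-15-oic acid (CNP0328312.2)
Conditions: CF3CO2H, CH2Cl2, 0 °C
Reagents that add atoms: none
Why: Acidolysis of the tert-butyl ester (loss of 2-methylpropene through the tert-butyl cation) should free the C15 acid, while the acetate, the isovalerate and both alkenes tolerate cold trifluoroacetic acid.

Compound list
1 | β-cyclocitral (2,6,6-trimethylcyclohex-1-ene-1-carbaldehyde) | CC1=C(C=O)C(C)(C)CCC1 | starting material
2 | 2-chloro-1-(2,6,6-trimethylcyclohex-1-en-1-yl)ethan-1-ol (racemic) | CC1=C(C(O)CCl)C(C)(C)CCC1 | intermediate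
3 | 2-chloro-1-(2,6,6-trimethylcyclohex-1-en-1-yl)ethan-1-one | CC1=C(C(=O)CCl)C(C)(C)CCC1 | intermediate
4 | 3-methylbutanoic acid | CC(C)CC(=O)O | starting material
5 | 2-oxo-2-(2,6,6-trimethylcyclohex-1-en-1-yl)ethyl 3-methylbutanoate | CC(C)CC(=O)OCC(=O)C1=C(C)CCCC1(C)C | intermediate
6 | (Z)-2-(tert-butyldimethylsilyloxy)-2-(2,6,6-trimethylcyclohex-1-en-1-yl)vinyl 3-methylbutanoate | CC(C)CC(=O)O/C=C(\O[Si](C)(C)C(C)(C)C)C1=C(C)CCCC1(C)C | intermediate
7 | but-2-yn-1-ol | CC#CCO | starting material
8 | but-2-ynal | CC#CC=O | intermediate
9 | (7S,10S)-6-(tert-butyldimethylsilyloxy)-7α-(3-methylbutanoyloxy)-12,13,14,15,16-pentanorlabda-5,8-dien-11-al (ring B cyclohexa-1,4-diene, C9 formyl, C8 methyl, 10β-methyl) | O=CC1=C(C)[C@H](OC(=O)CC(C)C)C(O[Si](C)(C)C(C)(C)C)=C2C(C)(C)CCC[C@]12C | intermediate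
10 | 6-(tert-butyldimethylsilyloxy)-7α-(3-methylbutanoyloxy)-13,14,15,16-tetranorlabda-5,8,11-triene (C9 vinyl) | C=CC1=C(C)[C@H](OC(=O)CC(C)C)C(O[Si](C)(C)C(C)(C)C)=C2C(C)(C)CCC[C@]12C | intermediate
11 | tert-butyl 3-oxobutanoate | CC(=O)CC(=O)OC(C)(C)C | starting material
12 | tert-butyl (E)-3-(trifluoromethylsulfonyloxy)but-2-enoate | C/C(OS(=O)(=O)C(F)(F)F)=C\C(=O)OC(C)(C)C | intermediate
13 | 9-borabicyclo[3.3.1]nonane (9-BBN, used as its dimer) | B1C2CCCC1CCC2 | starting material
14 | 12-(9-borabicyclo[3.3.1]nonan-9-yl)-6-(tert-butyldimethylsilyloxy)-7α-(3-methylbutanoyloxy)-13,14,15,16-tetranorlabda-5,8-diene | C1CCC2CCCC1B2CCC3=C(C)[C@H](OC(=O)CC(C)C)C(O[Si](C)(C)C(C)(C)C)=C4C(C)(C)CCC[C@]34C | intermediate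
15 | tert-butyl (13E)-6-(tert-butyldimethylsilyloxy)-7α-(3-methylbutanoyloxy)labda-5,8,13-trien-15-oate | CC(C)(C)OC(=O)/C=C(C)/CCC1=C(C)[C@H](OC(=O)CC(C)C)C(O[Si](C)(C)C(C)(C)C)=C2C(C)(C)CCC[C@]12C | intermediate
16 | tert-butyl (13E)-7α-(3-methylbutanoyloxy)-6-oxo-5α-labda-8,13-dien-15-oate (trans ring fusion) | O=C1[C@@H](OC(=O)CC(C)C)C(C)=C(CC/C(C)=C/C(=O)OC(C)(C)C)[C@@]2(C)CCCC(C)(C)[C@H]12 | intermediate
17 | tert-butyl (13E)-6β-hydroxy-7α-(3-methylbutanoyloxy)-5α-labda-8,13-dien-15-oate | O[C@@H]1[C@@H](OC(=O)CC(C)C)C(C)=C(CC/C(C)=C/C(=O)OC(C)(C)C)[C@@]2(C)CCCC(C)(C)[C@H]12 | intermediate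
18 | tert-butyl (13E)-6β-acetoxy-7α-(3-methylbutanoyloxy)-5α-labda-8,13-dien-15-oate | CC(=O)O[C@@H]1[C@@H](OC(=O)CC(C)C)C(C)=C(CC/C(C)=C/C(=O)OC(C)(C)C)[C@@]2(C)CCCC(C)(C)[C@H]12 | intermediate
19 | (5S,6S,7S,10S,13E)-6β-acetoxy-7α-(3-methylbutanoyloxy)labda-8,13-dien-15-oic acid (CNP0328312.2) | CC(=O)O[C@@H]1[C@@H](OC(=O)CC(C)C)C(C)=C(CC/C(C)=C/C(=O)O)[C@@]2(C)CCCC(C)(C)[C@H]12 | target

Total step count: 13.
Longest linear sequence: 11 steps from β-cyclocitral (steps 1–4, 6, 7, 9–13); steps 5 and 8 are one-step side branches.

Steps most likely to fail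

1. Step 6. The twisted diene may not reach the s-cis geometry at temperatures where the catalyst still discriminates the faces of the ynal. The enol ether may add to the formyl carbon (aldol pathway) or transfer silicon instead of closing the ring. Enantiofacial control may be eroded by the fully substituted C10 terminus. The fallback sets out from 6 and 8 and gives up catalyst control. The two are heated without Lewis acid (toluene, 110 °C, sealed tube, radical inhibitor; or 12 kbar, CH2Cl2, rt), conditions under which dienes of this class add activated alkynes. The Z geometry still fixes the relative configuration, so the product should be the racemate made of 9 and its mirror image, the (7R,10R)-aldehyde ent-9 F1. Preparative chromatography on a chiral stationary phase separates the two, and the route is rejoined at 9.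

2. Step 10. Protonation at C5 may occur in part on the β face and give the cis ring fusion, and the freed β,γ-unsaturated α-acyloxy ketone may enolise toward C7. The fallback sets out from 15. The desilylation is run as before and any cis-fused ketone, the 5β epimer of 16 F2, is not separated. The mixture is then equilibrated with catalytic 1,8-diazabicyclo[5.4.0]undec-7-ene in toluene at rt, so that control passes from kinetic protonation to thermodynamic epimerisation. The trans-fused ketone with the axial 7α-acyloxy group should be the most stable β,γ-unsaturated isomer (trans fusion, no allylic strain between O7 and the C8 methyl). The equilibration is stopped before the alkene moves into conjugation, and the route is rejoined at 16.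

3. Step 12. Acylation of the 6β hydroxyl, shielded by the syn-axial methyl groups on C4 and C10, may stall, and forcing conditions may cause elimination or ester scrambling. The fallback sets out from 17. The alcohol is deprotonated with LiN(SiMe3)2 (THF, −78 °C) to the lithium alkoxide of 17 F3, which is acylated at once with acetyl chloride (−78 to 0 °C). Acylation of a pre-formed alkoxide is the standard answer to hydroxyl groups that resist amine-catalysed acylation, and the trans-diaxial arrangement of O6 and O7 rules out acyl migration. The route is rejoined at 18.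

Further compounds
F1 | step 6 | ent-9, (7R,10R) mirror image of 9 | O=CC1=C(C)[C@@H](OC(=O)CC(C)C)C(O[Si](C)(C)C(C)(C)C)=C2C(C)(C)CCC[C@@]12C
F2 | step 10 | tert-butyl (13E)-7α-(3-methylbutanoyloxy)-6-oxo-5β-labda-8,13-dien-15-oate (cis-fused 5-epimer of 16) | O=C1[C@@H](OC(=O)CC(C)C)C(C)=C(CC/C(C)=C/C(=O)OC(C)(C)C)[C@@]2(C)CCCC(C)(C)[C@@H]12
F3 | step 12 | lithium alkoxide of 17 | [Li+].[O-][C@@H]1[C@@H](OC(=O)CC(C)C)C(C)=C(CC/C(C)=C/C(=O)OC(C)(C)C)[C@@]2(C)CCCC(C)(C)[C@H]12
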